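## The problem

The target **24** is a 1,4-dimethylcyclohexene that carries two 7-methoxycoumarin units. The carbocycle is numbered C1 (quaternary: methyl and an (E)-ethenyl arm ending at C6 of coumarin A), C2, C3, C4 (methyl, C4=C5), C5 and C6 (CH bonded to C6 of coumarin B). The only stereocentres are the neighbours C1 (R) and C6 (S), with the C1 methyl group and the C6 aryl group on the same ring face. Neither centre can be relied on to control the other by size, because the methyl group, the C2 methylene and the alkenyl arm on C1 differ little in bulk. Both centres therefore have to come from one stereospecific event, and the absolute sense from a catalyst. The two lactones are Michael acceptors and acylating agents that do not survive organolithium or Grignard reagents or hydroxide. C6–H is benzylic and allylic. The arm alkene and C4=C5 form a 1,5-diene across C1–C6 that could undergo Cope rearrangement on strong heating. The enabling feature is that C1 and C6 map onto the two carbons of a trisubstituted alkene C(CH3)=CH. If C2 and the aryl ring of coumarin B add to opposite faces of that alkene while C1 keeps boron as a place-holder for the arm, a (Z)-alkene gives exactly the methyl-cis-to-aryl relationship. C4=C5 is then a ring-closing metathesis site, and both coumarins can be attached or built late.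

## Retrosynthesis

**Coumarin B (24 ⇒ 23 ⇒ 22 ⇒ 21).** The C4–C4a bond and the lactone acyl–oxygen bond of coumarin B are cut, leading back through aryl propiolate **23** and phenol **22** to silyl ether **21**. This lets the C6 aryl group travel through the organometallic steps as a 2-methoxy-4-silyloxyphenyl group with no lactone. Carrying coumarin B intact would expose it to the vinyl Grignard step. The ring carbon that must attack the alkyne is para to the methoxy group and is the only activated, unhindered position. The forward reaction must be a mild 6-endo hydroarylation that leaves two alkenes and coumarin A alone.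

**Arm (21 ⇒ 16 + 20).** The bond between C6 of coumarin A and the arm is cut (Heck reaction of vinylcyclohexene **16** with bromocoumarin **20**). Cutting the arm C=C bond instead would need a neopentyl aldehyde on C1 and an olefination whose geometry is not guaranteed. In the Heck reaction the E geometry follows from the mechanism, and a vinyl group on a quaternary carbon cannot isomerise. **20** comes from aldehyde **17** by bromination (**18**) and a one-flask Wittig–lactonisation.

**Vinyl group on C1 (16 ⇒ 13).** The C1–vinyl bond is traced to a C1–boron bond (Zweifel olefination of tertiary boronate **13**). This is the reason for keeping boron on C1: it is exchanged for carbon with retention, so the quaternary centre is made as a boron-bearing centre. The step has to take place before any lactone is in the molecule.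

**Ring (13 ⇒ 12).** C4=C5 is cut by ring-closing metathesis of diene **12**, whose 1,1-disubstituted alkene supplies C4 with its methyl group and whose isobutenyl group supplies C5. The precursor is acyclic and the step touches neither stereocentre.

**Key disconnection (12 ⇒ 4 + 10 + 7).** C1–C2 and C6–aryl are cut together. Dienyl boronate **4**, organolithium **10** (from iodide **9**) and aryl triflate **7** are joined by a palladium-catalysed conjunctive coupling. The alkyl group migrates from boron to the boron-bearing carbon anti to palladium, and the aryl group is delivered to the neighbouring carbon. Cutting C1–C6 instead (sigmatropic or allyl–allyl logic) or only C6–aryl (conjugate addition) would leave the quaternary centre to separate chemistry. Here three simple achiral pieces give both centres in one step, relative configuration from the Z geometry of **4**, absolute configuration from the ligand. A terminal vinyl group on the β-carbon would leave an unhindered diene terminus open to 1,4-attack by palladium. The terminus is therefore capped with two methyl groups, which are lost as isobutene in the metathesis.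

**Boronate (4 ⇒ 3 ⇒ 2 ⇒ 1).** The isobutenyl alkene is cut by Wittig olefination of enal **3**, which comes from allylic alcohol **2** and this from but-2-yn-1-ol **1** by copper-catalysed syn borylation. Direct hydroboration of a 1,3-enyne would be shorter, but copper–boron and copper–hydride species tend to add to the alkene of such enynes or give allenes. The propargylic alcohol directs boron reliably to the remote alkyne carbon and fixes the geometry.

**Other partners (7 ⇒ 6 ⇒ 5; 9 ⇒ 8).** Triflate **7** comes from 2-methoxyhydroquinone **5** by silylation of the unhindered hydroxyl (**6**) and triflation. Iodide **9** comes from bromide **8**, because lithium–iodine exchange is cleaner than lithium–bromine exchange for a primary halide.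

## Roads not taken

**Alternative 1: vinylsilane-terminated cyclisation onto a benzylic cation.** The cut is the C5–C6 ring bond. Benzylic carbinol A1 already carries coumarin B, the C1 quaternary centre (methyl, silyloxymethyl) and a (Z)-vinylsilane. A Lewis acid ionises it, the silicon-bearing carbon attacks the cation in a 6-endo closure, and loss of silicon gives cyclohexene A2.
- Merits: every reaction type is established, either carbinol epimer converges on one cation, silicon fixes the position of C4=C5, and coumarin B needs no late construction.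
- Weak points: C1 must be made enantiopure beforehand in an open chain. C6 is then set only by the modest size difference between CH3 and CH2OSi. A benzylic cation beside a quaternary carbon invites 1,2-shifts, and the Lewis acid must coexist with the lactone. The silyloxymethyl group still has to become the (E)-arm by oxidation and an olefination of uncertain geometry.
- Comparison: this road is better in asking for no reaction beyond precedent. The chosen plan sets against it that both stereocentres come from one stereospecific event, that the arm geometry is guaranteed by the Heck step, and that the sequence is shorter.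

**Alternative 2: three-component arylation–alkenylation of a cyclohexenone.** The cuts are C6–aryl and C1–arm. Arylzinc chloride A4 of coumarin B adds to (S)-2,5-dimethylcyclohex-2-enone A3 trans to the ring methyl group, and the enolate is alkenylated by bromoalkene A5 trans to the new aryl group, giving ketone A6.
- Merits: both coumarins arrive intact, the ring is bought, and trans addition and trapping on a cyclohexenone is as dependable for relative configuration as the chosen plan. In convergence it is better, since all carbons are in place after one step.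
- Weak points: A6 has its carbonyl at C2 and a saturated C4–C5 unit. Reaching **24** means deleting a carbonyl beside a quaternary centre and creating C4=C5 two carbons away from any functional group, in the presence of two lactones. The alkenylation of a hindered α-methyl enolate with a base-sensitive coumarin partner is also demanding.
- Comparison: the chosen plan places the double bond by metathesis exactly where it is needed and has no carbonyl to remove. It pays with a late construction of coumarin B.

**Alternative 3: geometry-transferring Diels–Alder reaction, then silicon shift.** The cuts are C1–C2 and C5–C6. The (E)-enal A7 serves as the C6–C1 dienophile and reacts with silyl diene A8 under a cationic chiral oxazaborolidine to give cycloadduct A9. Protodesilylation of the allylsilane then moves the double bond to C4=C5.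
- Merits: ring and both stereocentres form in one step, and the relative configuration follows from the dienophile geometry as securely as it follows from the alkene geometry in the chosen plan. For ring construction it is the more economical road.
- Weak points: A7 is a trisubstituted enal with a strongly donating β-aryl group, a poor dienophile. The Lewis acid must select the aldehyde over the more basic lactone. The silicon shift needs acid in a molecule with a benzylic, allylic C6–H. The aldehyde still has to become the (E)-arm by olefination.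
- Comparison: the chosen plan does not depend on the electrophilicity of a deactivated enal and secures the arm geometry by the Heck step. It pays with one step beyond precedent.

Key step: step 7

Assumption: the (Sp,Sp) antipode of the ferrocenyl bisphosphine is taken to give the (5R,6S) series of **12** by extension of its behaviour with simpler alkenyl boronates; should the sense be opposite, the (Rp,Rp) antipode is used and nothing else changes.

## Steps

Step 1
Reactants: 1 but-2-yn-1-ol
Product: 2 (Z)-3-(4,4,5,5-tetramethyl-1,3,2-dioxaborolan-2-yl)but-2-en-1-ol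
Conditions: B2pin2 (1.1 equiv), CuCl (5 mol %), PPh3 (6 mol %), NaOt-Bu (15 mol %), MeOH (2 equiv), THF, rt
Reagents that add atoms: bis(pinacolato)diboron, CC1(C)OB(OC1(C)C)B1OC(C)(C)C(C)(C)O1
Why: Copper-catalysed formal hydroboration (syn borylcupration, then protonation by methanol); boron goes to the alkyne carbon remote from the hydroxymethyl group, so H and B end cis and the methyl group cis to CH2OH, which fixes the alkene geometry that later becomes the C1/C6 relative configuration.

Step 2
Reactants: 2 (Z)-3-(4,4,5,5-tetramethyl-1,3,2-dioxaborolan-2-yl)but-2-en-1-ol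
Product: 3 (Z)-3-(4,4,5,5-tetramethyl-1,3,2-dioxaborolan-2-yl)but-2-enal
Conditions: MnO2 (excess), CH2Cl2, rt
Reagents that add atoms: none
Why: Allylic alcohols are oxidised selectively by MnO2 under neutral conditions that leave the alkenyl boronate and the alkene geometry untouched.

Step 3
Reactants: 3 (Z)-3-(4,4,5,5-tetramethyl-1,3,2-dioxaborolan-2-yl)but-2-enal
Product: 4 4,4,5,5-tetramethyl-2-[(2Z)-5-methylhexa-2,4-dien-2-yl]-1,3,2-dioxaborolane
Conditions: i-PrPPh3I, NaN(SiMe3)2, THF, 0 °C; then 3, −78 °C → 0 °C
Reagents that add atoms: isopropyltriphenylphosphonium iodide, CC(C)[P+](c1ccccc1)(c1ccccc1)c1ccccc1.[I-]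
Why: Wittig olefination with a non-stabilised ylide adds 1,2 to the enal; the new alkene terminus carries two identical methyl groups, so no new geometric isomer arises and the geometry set in step 1 is not touched.

Step 4
Reactants: 5 2-methoxybenzene-1,4-diol
Product: 6 2-methoxy-4-(triisopropylsilyloxy)phenol
Conditions: i-Pr3SiCl (1.0 equiv), imidazole, CH2Cl2, 0 °C
Reagents that add atoms: chlorotriisopropylsilane, CC(C)[Si](Cl)(C(C)C)C(C)C
Why: Silylation with a bulky chlorosilane goes to the unhindered 4-hydroxyl; the 1-hydroxyl is flanked by the methoxy group and hydrogen-bonded to it.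

Step 5
Reactants: 6 2-methoxy-4-(triisopropylsilyloxy)phenol
Product: 7 2-methoxy-4-(triisopropylsilyloxy)phenyl trifluoromethanesulfonate
Conditions: Tf2O, pyridine, CH2Cl2, 0 °C
Reagents that add atoms: trifluoromethanesulfonic anhydride, O=S(=O)(OS(=O)(=O)C(F)(F)F)C(F)(F)F
Why: Standard O-triflation of a phenol; the aryl triisopropylsilyl ether is stable to these conditions.

Step 6
Reactants: 8 4-bromo-2-methylbut-1-ene
Product: 9 4-iodo-2-methylbut-1-ene
Conditions: NaI, acetone, reflux
Reagents that add atoms: sodium iodide, [Na+].[I-]
Why: Finkelstein exchange; the primary iodide is wanted because lithium–iodine exchange with t-BuLi is clean, whereas the bromide reacts partly by radical paths.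

Step 7
Reactants: 9 4-iodo-2-methylbut-1-ene; 4 4,4,5,5-tetramethyl-2-[(2Z)-5-methylhexa-2,4-dien-2-yl]-1,3,2-dioxaborolane; 7 2-methoxy-4-(triisopropylsilyloxy)phenyl trifluoromethanesulfonate
Product: 12 2-[(5R,6S)-6-[2-methoxy-4-(triisopropylsilyloxy)phenyl]-2,5,8-trimethylnona-1,7-dien-5-yl]-4,4,5,5-tetramethyl-1,3,2-dioxaborolane, via (3-methylbut-3-enyl)lithium 10 (not isolated), via lithium alkyl(dienyl)(pinacolato)borate 11 (not isolated)
Conditions: t-BuLi (2 equiv), pentane/Et2O, −78 °C; 4, −78 °C → rt; solvent exchange to THF; Pd(OAc)2 (2 mol %), (Sp,Sp)-MandyPhos ligand C64H74FeN2O4P2 (2.4 mol %), KOSO2CF3 (2 equiv), 7, 60 °C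
Reagents that add atoms: none
Why: Proposed new method: t-BuLi converts 9 into organolithium 10, which adds to boron of 4 to give ate complex 11; oxidative addition of 7 to zerovalent palladium gives a cationic arylpalladium triflate (divalent palladium) that binds the boron-bearing alkene of 11, the 3-methylbut-3-enyl group shifts from boron to the boron-bearing carbon on the face opposite to palladium, and C(sp3)–aryl reductive elimination follows, forming C1–C2 and C6–aryl of the later ring and closing no ring. The closest known reaction type is the palladium-catalysed enantioselective conjunctive cross-coupling of alkenylboron ate complexes with aryl triflates, established separately for α-substituted and for β-substituted alkenyl boronates but not for this α-methyl, β-alkenyl combination. The boron-bearing centre (C5 of 12, later ring C1) is set by the alkene face that palladium takes under control of the chiral ferrocenyl bisphosphine, since the migrating group must enter anti to the metal. The aryl-bearing centre (C6 of 12) follows from it, because the aryl group is delivered from palladium to the face opposite the migrating group, so the Z geometry of 4 becomes the methyl-cis-to-aryl relationship. The step needs attack at the β-carbon and not at the diene terminus; the two methyl groups on that terminus block 1,4-attack, Heck insertion and reductive elimination from the far end of any allylpalladium intermediate. It also needs the metallate shift to outrun direct transfer of a group from boron to palladium, which is served by the triflate-derived cationic palladium centre and by KOSO2CF3 as iodide scavenger.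

Step 8
Reactants: 12 2-[(5R,6S)-6-[2-methoxy-4-(triisopropylsilyloxy)phenyl]-2,5,8-trimethylnona-1,7-dien-5-yl]-4,4,5,5-tetramethyl-1,3,2-dioxaborolane
Product: 13 2-[(1R,2S)-2-[2-methoxy-4-(triisopropylsilyloxy)phenyl]-1,4-dimethylcyclohex-3-en-1-yl]-4,4,5,5-tetramethyl-1,3,2-dioxaborolane
Conditions: second-generation Hoveyda–Grubbs catalyst (C31H38Cl2N2ORu, 5–10 mol %), toluene, 80 °C, argon sparge
Reagents that add atoms: none
Why: Ring-closing metathesis between the 1,1-disubstituted and the trisubstituted alkene gives the trisubstituted C4=C5 bond in a six-membered ring with loss of volatile isobutene; the phosphine-free catalyst is chosen because both partners are hindered, and neither stereocentre is involved.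

Step 9
Reactants: 13 2-[(1R,2S)-2-[2-methoxy-4-(triisopropylsilyloxy)phenyl]-1,4-dimethylcyclohex-3-en-1-yl]-4,4,5,5-tetramethyl-1,3,2-dioxaborolane
Product: 16 triisopropyl[4-[(1S,6R)-6-ethenyl-3,6-dimethylcyclohex-2-en-1-yl]-3-methoxyphenoxy]silane, via bromomagnesium vinylboronate complex 14 (not isolated), via β-iodoalkyl pinacol boronate 15 (not isolated)
Conditions: CH2=CHMgBr (4 equiv), THF, rt; I2, MeOH, −78 °C; NaOMe, MeOH, −78 °C → rt
Reagents that add atoms: vinylmagnesium bromide, C=C[Mg]Br
Why: Zweifel olefination: the Grignard reagent forms ate complex 14, iodine triggers 1,2-migration of the tertiary alkyl group to give 15, and methoxide induces anti elimination of boron and iodide; the migrating carbon keeps its configuration, so C1 is transferred with retention, and no lactone is yet present to be attacked.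

Step 10
Reactants: 17 2-hydroxy-4-methoxybenzaldehyde
Product: 18 5-bromo-2-hydroxy-4-methoxybenzaldehyde
Conditions: Br2 (1.05 equiv), CH2Cl2, 0 °C
Reagents that add atoms: bromine, BrBr
Why: Electrophilic aromatic bromination at C5, para to the hydroxyl and ortho to the methoxy group; C3 between the two oxygen substituents is hindered.

Step 11
Reactants: 18 5-bromo-2-hydroxy-4-methoxybenzaldehyde
Product: 20 6-bromo-7-methoxychromen-2-one, via ethyl 3-(5-bromo-2-hydroxy-4-methoxyphenyl)prop-2-enoate 19 (not isolated)
Conditions: Ph3P=CHCO2Et, N,N-diethylaniline, reflux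
Reagents that add atoms: ethyl (triphenylphosphoranylidene)acetate, CCOC(=O)C=P(c1ccccc1)(c1ccccc1)c1ccccc1
Why: Wittig olefination of the salicylaldehyde, then thermal E/Z equilibration and lactonisation of cinnamate 19, the classical one-flask coumarin synthesis.

Step 12
Reactants: 16 triisopropyl[4-[(1S,6R)-6-ethenyl-3,6-dimethylcyclohex-2-en-1-yl]-3-methoxyphenoxy]silane; 20 6-bromo-7-methoxychromen-2-one
Product: 21 7-methoxy-6-[(E)-2-[(1R,2S)-2-[2-methoxy-4-(triisopropylsilyloxy)phenyl]-1,4-dimethylcyclohex-3-en-1-yl]ethenyl]chromen-2-one
Conditions: Pd2(dba)3 (C51H42O3Pd2, 2.5 mol %), [HP(t-Bu)3]BF4 (10 mol %), Cy2NMe, 1,4-dioxane, 80 °C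
Reagents that add atoms: none
Why: Heck reaction: the arylpalladium bromide adds to the unhindered terminus of the monosubstituted alkene, and syn β-hydride elimination can only use the benzylic hydrogens because C1 is quaternary, so the (E)-alkene forms without isomerisation; the bulky electron-rich phosphine allows a temperature at which the 1,5-diene and the lactone are safe.

Step 13
Reactants: 21 7-methoxy-6-[(E)-2-[(1R,2S)-2-[2-methoxy-4-(triisopropylsilyloxy)phenyl]-1,4-dimethylcyclohex-3-en-1-yl]ethenyl]chromen-2-one
Product: 22 6-[(E)-2-[(1R,2S)-2-(4-hydroxy-2-methoxyphenyl)-1,4-dimethylcyclohex-3-en-1-yl]ethenyl]-7-methoxychromen-2-one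
Conditions: Bu4NF, AcOH, THF, 0 °C
Reagents that add atoms: none
Why: Fluoride cleaves the aryl silyl ether; acetic acid buffers the phenoxide so that the lactone and the benzylic C6–H are not exposed to base.

Step 14
Reactants: 22 6-[(E)-2-[(1R,2S)-2-(4-hydroxy-2-methoxyphenyl)-1,4-dimethylcyclohex-3-en-1-yl]ethenyl]-7-methoxychromen-2-one
Product: 23 3-methoxy-4-[(1S,6R)-6-[(E)-2-(7-methoxy-2-oxochromen-6-yl)ethenyl]-3,6-dimethylcyclohex-2-en-1-yl]phenyl prop-2-ynoate
Conditions: HC≡CCO2H, DCC, DMAP (cat.), CH2Cl2, 0 °C
Reagents that add atoms: propiolic acid, C#CC(=O)O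
Why: Steglich-type carbodiimide esterification of the unhindered phenol at low temperature, the usual way to aryl propiolates.

Step 15
Reactants: 23 3-methoxy-4-[(1S,6R)-6-[(E)-2-(7-methoxy-2-oxochromen-6-yl)ethenyl]-3,6-dimethylcyclohex-2-en-1-yl]phenyl prop-2-ynoate
Product: 24 7-methoxy-6-[(E)-2-[(1R,2S)-2-(7-methoxy-2-oxochromen-6-yl)-1,4-dimethylcyclohex-3-en-1-yl]ethenyl]chromen-2-one
Conditions: [(2-biphenylyl)(t-Bu)2P]Au(NCMe)SbF6 (2–5 mol %), CH2Cl2, rt
Reagents that add atoms: none
Why: Gold-catalysed intramolecular hydroarylation: the cationic univalent gold complex activates the alkyne for 6-endo attack by the arene carbon ortho to the ester oxygen and para to the methoxy group, the only activated and unhindered position, and protodeauration gives coumarin B; the alkenes bind cationic gold far less well than the alkyne, and the stereocentres are remote.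

## Compound list

1 | but-2-yn-1-ol | CC#CCO | starting material
2 | (Z)-3-(4,4,5,5-tetramethyl-1,3,2-dioxaborolan-2-yl)but-2-en-1-ol | C/C(=C\CO)B1OC(C)(C)C(C)(C)O1 | intermediate
3 | (Z)-3-(4,4,5,5-tetramethyl-1,3,2-dioxaborolan-2-yl)but-2-enal | C/C(=C\C=O)B1OC(C)(C)C(C)(C)O1 | intermediate
4 | 4,4,5,5-tetramethyl-2-[(2Z)-5-methylhexa-2,4-dien-2-yl]-1,3,2-dioxaborolane | C/C(=C\C=C(C)C)B1OC(C)(C)C(C)(C)O1 | intermediate
5 | 2-methoxybenzene-1,4-diol | COc1cc(O)ccc1O | starting material
6 | 2-methoxy-4-(triisopropylsilyloxy)phenol | COc1cc(O[Si](C(C)C)(C(C)C)C(C)C)ccc1O | intermediate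
7 | 2-methoxy-4-(triisopropylsilyloxy)phenyl trifluoromethanesulfonate | COc1cc(O[Si](C(C)C)(C(C)C)C(C)C)ccc1OS(=O)(=O)C(F)(F)F | intermediate
8 | 4-bromo-2-methylbut-1-ene | CC(=C)CCBr | starting material
9 | 4-iodo-2-methylbut-1-ene | CC(=C)CCI | intermediate
10 | (3-methylbut-3-enyl)lithium | [Li]CCC(C)=C | intermediate (not isolated)
11 | lithium (3-methylbut-3-enyl)[(2Z)-5-methylhexa-2,4-dien-2-yl](pinacolato)borate | [Li+].C/C(=C\C=C(C)C)[B-]1(CCC(C)=C)OC(C)(C)C(C)(C)O1 | intermediate (not isolated)
12 | 2-[(5R,6S)-6-[2-methoxy-4-(triisopropylsilyloxy)phenyl]-2,5,8-trimethylnona-1,7-dien-5-yl]-4,4,5,5-tetramethyl-1,3,2-dioxaborolane | CC1(C)OB(OC1(C)C)[C@@](C)(CCC(C)=C)[C@H](C=C(C)C)c1ccc(O[Si](C(C)C)(C(C)C)C(C)C)cc1OC | intermediate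
13 | 2-[(1R,2S)-2-[2-methoxy-4-(triisopropylsilyloxy)phenyl]-1,4-dimethylcyclohex-3-en-1-yl]-4,4,5,5-tetramethyl-1,3,2-dioxaborolane | CC1(C)OB(OC1(C)C)[C@@]2(C)CCC(C)=C[C@@H]2c2ccc(O[Si](C(C)C)(C(C)C)C(C)C)cc2OC | intermediate
14 | bromomagnesium ethenyl[(1R,2S)-2-[2-methoxy-4-(triisopropylsilyloxy)phenyl]-1,4-dimethylcyclohex-3-en-1-yl](pinacolato)borate | C=C[B-]1(OC(C)(C)C(C)(C)O1)[C@@]2(C)CCC(C)=C[C@@H]2c2ccc(O[Si](C(C)C)(C(C)C)C(C)C)cc2OC.[Mg+2].[Br-] | intermediate (not isolated)
15 | 2-[2-iodo-1-[(1R,2S)-2-[2-methoxy-4-(triisopropylsilyloxy)phenyl]-1,4-dimethylcyclohex-3-en-1-yl]ethyl]-4,4,5,5-tetramethyl-1,3,2-dioxaborolane (both epimers at the boron-bearing carbon) | ICC(B1OC(C)(C)C(C)(C)O1)[C@@]2(C)CCC(C)=C[C@@H]2c2ccc(O[Si](C(C)C)(C(C)C)C(C)C)cc2OC | intermediate (not isolated)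
16 | triisopropyl[4-[(1S,6R)-6-ethenyl-3,6-dimethylcyclohex-2-en-1-yl]-3-methoxyphenoxy]silane | C=C[C@@]1(C)CCC(C)=C[C@@H]1c1ccc(O[Si](C(C)C)(C(C)C)C(C)C)cc1OC | intermediate
17 | 2-hydroxy-4-methoxybenzaldehyde | COc1ccc(C=O)c(O)c1 | starting material
18 | 5-bromo-2-hydroxy-4-methoxybenzaldehyde | COc1cc(O)c(C=O)cc1Br | intermediate
19 | ethyl 3-(5-bromo-2-hydroxy-4-methoxyphenyl)prop-2-enoate (E/Z mixture) | CCOC(=O)C=Cc1cc(Br)c(OC)cc1O | intermediate (not isolated)
20 | 6-bromo-7-methoxychromen-2-one | COc1cc2oc(=O)ccc2cc1Br | intermediate
21 | 7-methoxy-6-[(E)-2-[(1R,2S)-2-[2-methoxy-4-(triisopropylsilyloxy)phenyl]-1,4-dimethylcyclohex-3-en-1-yl]ethenyl]chromen-2-one | COc1cc2oc(=O)ccc2cc1/C=C/[C@@]1(C)CCC(C)=C[C@@H]1c1ccc(O[Si](C(C)C)(C(C)C)C(C)C)cc1OC | intermediate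
22 | 6-[(E)-2-[(1R,2S)-2-(4-hydroxy-2-methoxyphenyl)-1,4-dimethylcyclohex-3-en-1-yl]ethenyl]-7-methoxychromen-2-one | COc1cc2oc(=O)ccc2cc1/C=C/[C@@]1(C)CCC(C)=C[C@@H]1c1ccc(O)cc1OC | intermediate
23 | 3-methoxy-4-[(1S,6R)-6-[(E)-2-(7-methoxy-2-oxochromen-6-yl)ethenyl]-3,6-dimethylcyclohex-2-en-1-yl]phenyl prop-2-ynoate | COc1cc2oc(=O)ccc2cc1/C=C/[C@@]1(C)CCC(C)=C[C@@H]1c1ccc(OC(=O)C#C)cc1OC | intermediate
24 | 7-methoxy-6-[(E)-2-[(1R,2S)-2-(7-methoxy-2-oxochromen-6-yl)-1,4-dimethylcyclohex-3-en-1-yl]ethenyl]chromen-2-one | COc1cc2oc(=O)ccc2cc1/C=C/[C@@]1(C)CCC(C)=C[C@@H]1c1cc2ccc(=O)oc2cc1OC | target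

## Step count and least certain steps

Total: 15 steps. Longest linear sequence: 10 steps (steps 1, 2, 3, 7, 8, 9, 12, 13, 14, 15).

**Step 7 (key step, proposed new method).** Two processes are most likely to interfere.
- The trisubstituted boron-bearing alkene may bind the arylpalladium cation too slowly, so that direct transfer of the alkenyl or alkyl group from boron to palladium (a Suzuki-type path) overtakes the metallate shift.
- Palladium may still engage the conjugated diene away from the β-carbon, with loss of regio- and stereocontrol.

A first adjustment inside the approach would be a more shielding diol on boron. The fallback uses known chemistry, sets out from 1, 9 and 7, and rejoins the route at 16: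
- trans-Hydroalumination of 1 with NaAlH2(OCH2CH2OCH3)2 and iodination give (Z)-3-iodobut-2-en-1-ol F1.
- Organolithium 10 (from 9) is transmetallated with ZnCl2 to (3-methylbut-3-enyl)zinc chloride F2. Negishi coupling of F2 with F1 (Pd(PPh3)4) gives (2Z)-3,7-dimethylocta-2,7-dien-1-ol F3.
- Mesylation of F3 in the presence of LiCl gives (2Z)-1-chloro-3,7-dimethylocta-2,7-diene F4.
- Suzuki–Miyaura coupling of 7 with commercial (E)-3-(pinacolboryl)prop-2-en-1-ol (Pd(PPh3)4, K3PO4) gives (2E)-3-[2-methoxy-4-(triisopropylsilyloxy)phenyl]prop-2-en-1-ol F5. Palladium-catalysed borylation of this allylic alcohol with B2pin2 gives 2-[(2E)-3-[2-methoxy-4-(triisopropylsilyloxy)phenyl]prop-2-en-1-yl]-4,4,5,5-tetramethyl-1,3,2-dioxaborolane F6.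
- A palladium-catalysed enantioselective allyl–allyl cross-coupling of F4 with F6 (Pd2(dba)3, a chiral 6,6′-dimethoxybiphenyl-2,2′-diylbis(di-2-furylphosphine), CsF, THF/water) forms the C1–C6 bond by 3,3′-reductive elimination. This is a known way to 1,5-dienes with a quaternary centre next to an aryl-bearing tertiary one. It should give [4-[(3S,4R)-4-ethenyl-4,7-dimethylocta-1,7-dien-3-yl]-3-methoxyphenoxy]triisopropylsilane F7. On the chair model of that elimination, the Z chloride and the E boronate place methyl and aryl cis, and the ligand antipode sets the absolute sense.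
- Ring-closing metathesis of F7 (catalyst of step 8) closes C4=C5 with loss of ethylene and gives 16. The vinyl group on the quaternary carbon is the slowest of the three alkenes to engage, which is relied on to favour the six-membered ring.

**Step 8.** Initiation may be slow because one alkene is 1,1-disubstituted and the other trisubstituted and attached to a branched carbon; catalyst decay and ruthenium hydride-induced alkene migration could then compete. The fallback leaves metathesis, sets out from 12 and returns at 13. Ozonolysis of both alkenes (O3, CH2Cl2/MeOH, −78 °C, then Me2S) gives (2S,3R)-2-[2-methoxy-4-(triisopropylsilyloxy)phenyl]-3-methyl-6-oxo-3-(4,4,5,5-tetramethyl-1,3,2-dioxaborolan-2-yl)heptanal F8. Intramolecular McMurry coupling of the ketone and aldehyde carbons (TiCl3, Zn–Cu couple, DME, reflux) then forms C4=C5 directly. Boronic esters tolerate such low-valent titanium conditions; the main concern would be epimerisation of the α-aryl aldehyde.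

**Step 12.** Insertion into a vinyl group on a quaternary carbon may be slow. The arylpalladium intermediate could then decay by reduction or add to the C3=C4 bond of a second coumarin, and long heating with amine endangers the lactone. The fallback removes the coumarin from the coupling and builds both coumarins at the end; it sets out from 16 and 7 and returns at 24:
- Heck reaction of 16 with triflate 7 (Pd(OAc)2, P(o-tolyl)3, LiCl, Et3N, DMF) gives triisopropyl[3-methoxy-4-[(1S,6R)-6-[(E)-2-[2-methoxy-4-(triisopropylsilyloxy)phenyl]ethenyl]-3,6-dimethylcyclohex-2-en-1-yl]phenoxy]silane F9.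
- Double desilylation (Bu4NF, AcOH) gives 4-[(E)-2-[(1R,2S)-2-(4-hydroxy-2-methoxyphenyl)-1,4-dimethylcyclohex-3-en-1-yl]ethenyl]-3-methoxyphenol F10.
- Double esterification with propiolic acid (DCC) gives 4-[(E)-2-[(1R,2S)-1,4-dimethyl-2-[2-methoxy-4-(prop-2-ynoyloxy)phenyl]cyclohex-3-en-1-yl]ethenyl]-3-methoxyphenyl prop-2-ynoate F11.
- Twofold gold-catalysed hydroarylation under the conditions of step 15 closes both lactone rings to 24.

**Step 15.** The cationic gold complex may be diverted by the stilbene-type alkene or the coumarin carbonyl, so that hydration or cleavage of the propiolate ester overtakes a slow cyclisation. Adventitious acid could also move C4=C5 towards conjugation. The fallback changes the ring construction, sets out from 22 and returns at 24. Magnesium-mediated ortho-formylation of the phenol (MgCl2, Et3N, paraformaldehyde, MeCN) at the unhindered position para to the methoxy group gives 5-[(1S,6R)-6-[(E)-2-(7-methoxy-2-oxochromen-6-yl)ethenyl]-3,6-dimethylcyclohex-2-en-1-yl]-2-hydroxy-4-methoxybenzaldehyde F12. Treatment with (triphenylphosphoranylidene)ketene in toluene at 80–110 °C acylates the phenol and closes the lactone by intramolecular Wittig reaction. This stays well below the temperatures at which the 1,5-diene could rearrange.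

## Further compounds

F1 | step 7 | (Z)-3-iodobut-2-en-1-ol | C/C(I)=C/CO
F2 | step 7 | (3-methylbut-3-enyl)zinc chloride | C=C(C)CC[Zn]Cl
F3 | step 7 | (2Z)-3,7-dimethylocta-2,7-dien-1-ol | C/C(CCC(C)=C)=C/CO
F4 | step 7 | (2Z)-1-chloro-3,7-dimethylocta-2,7-diene | C/C(CCC(C)=C)=C/CCl
F5 | step 7 | (2E)-3-[2-methoxy-4-(triisopropylsilyloxy)phenyl]prop-2-en-1-ol | COc1cc(O[Si](C(C)C)(C(C)C)C(C)C)ccc1/C=C/CO
F6 | step 7 | 2-[(2E)-3-[2-methoxy-4-(triisopropylsilyloxy)phenyl]prop-2-en-1-yl]-4,4,5,5-tetramethyl-1,3,2-dioxaborolane | COc1cc(O[Si](C(C)C)(C(C)C)C(C)C)ccc1/C=C/CB1OC(C)(C)C(C)(C)O1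
F7 | step 7 | [4-[(3S,4R)-4-ethenyl-4,7-dimethylocta-1,7-dien-3-yl]-3-methoxyphenoxy]triisopropylsilane | C=C[C@@](C)(CCC(C)=C)[C@H](C=C)c1ccc(O[Si](C(C)C)(C(C)C)C(C)C)cc1OC
F8 | step 8 | (2S,3R)-2-[2-methoxy-4-(triisopropylsilyloxy)phenyl]-3-methyl-6-oxo-3-(4,4,5,5-tetramethyl-1,3,2-dioxaborolan-2-yl)heptanal | CC1(C)OB(OC1(C)C)[C@@](C)(CCC(C)=O)[C@H](C=O)c1ccc(O[Si](C(C)C)(C(C)C)C(C)C)cc1OC
F9 | step 12 | triisopropyl[3-methoxy-4-[(1S,6R)-6-[(E)-2-[2-methoxy-4-(triisopropylsilyloxy)phenyl]ethenyl]-3,6-dimethylcyclohex-2-en-1-yl]phenoxy]silane | COc1cc(O[Si](C(C)C)(C(C)C)C(C)C)ccc1/C=C/[C@@]1(C)CCC(C)=C[C@@H]1c1ccc(O[Si](C(C)C)(C(C)C)C(C)C)cc1OC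
F10 | step 12 | 4-[(E)-2-[(1R,2S)-2-(4-hydroxy-2-methoxyphenyl)-1,4-dimethylcyclohex-3-en-1-yl]ethenyl]-3-methoxyphenol | COc1cc(O)ccc1/C=C/[C@@]1(C)CCC(C)=C[C@@H]1c1ccc(O)cc1OC
F11 | step 12 | 4-[(E)-2-[(1R,2S)-1,4-dimethyl-2-[2-methoxy-4-(prop-2-ynoyloxy)phenyl]cyclohex-3-en-1-yl]ethenyl]-3-methoxyphenyl prop-2-ynoate | COc1cc(OC(=O)C#C)ccc1/C=C/[C@@]1(C)CCC(C)=C[C@@H]1c1ccc(OC(=O)C#C)cc1OC
F12 | step 15 | 5-[(1S,6R)-6-[(E)-2-(7-methoxy-2-oxochromen-6-yl)ethenyl]-3,6-dimethylcyclohex-2-en-1-yl]-2-hydroxy-4-methoxybenzaldehyde | COc1cc2oc(=O)ccc2cc1/C=C/[C@@]1(C)CCC(C)=C[C@@H]1c1cc(C=O)c(O)cc1OC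
A1 | alternative 1 | 6-[(2R,5Z)-2-[(tert-butyldiphenylsilyl)oxymethyl]-1-hydroxy-2,5-dimethyl-6-(trimethylsilyl)hex-5-en-1-yl]-7-methoxychromen-2-one (either carbinol epimer) | C[Si](C)(C)/C=C(/C)CC[C@](C)(CO[Si](c1ccccc1)(c1ccccc1)C(C)(C)C)C(O)c1cc2ccc(=O)oc2cc1OC
A2 | alternative 1 | 6-[(1S,6S)-6-[(tert-butyldiphenylsilyl)oxymethyl]-3,6-dimethylcyclohex-2-en-1-yl]-7-methoxychromen-2-one | CC(C)(C)[Si](OC[C@@]1(C)CCC(C)=C[C@@H]1c1cc2ccc(=O)oc2cc1OC)(c1ccccc1)c1ccccc1
A3 | alternative 2 | (S)-2,5-dimethylcyclohex-2-en-1-one | CC1=CC[C@H](C)CC1=O
A4 | alternative 2 | chloro(7-methoxy-2-oxochromen-6-yl)zinc | COc1cc2oc(=O)ccc2cc1[Zn]Cl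
A5 | alternative 2 | 6-[(E)-2-bromoethenyl]-7-methoxychromen-2-one | COc1cc2oc(=O)ccc2cc1/C=C/Br
A6 | alternative 2 | (2R,3R,5S)-3-(7-methoxy-2-oxochromen-6-yl)-2,5-dimethyl-2-[(E)-2-(7-methoxy-2-oxochromen-6-yl)ethenyl]cyclohexan-1-one | COc1cc2oc(=O)ccc2cc1/C=C/[C@@]1(C)C(=O)C[C@@H](C)C[C@@H]1c1cc2ccc(=O)oc2cc1OC
A7 | alternative 3 | (E)-3-(7-methoxy-2-oxochromen-6-yl)-2-methylprop-2-enal | COc1cc2oc(=O)ccc2cc1/C=C(\C)C=O
A8 | alternative 3 | (E)-trimethyl(2-methylbuta-1,3-dienyl)silane | C[Si](C)(C)/C=C(\C)C=C
A9 | alternative 3 | (1S,2R)-2-(7-methoxy-2-oxochromen-6-yl)-1,4-dimethyl-3-(trimethylsilyl)cyclohex-4-ene-1-carbaldehyde (silyl-bearing centre as formed) | O=C[C@@]1(C)CC=C(C)C([Si](C)(C)C)[C@@H]1c1cc2ccc(=O)oc2cc1OC
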